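**Retrosynthetic overview**
1. The succinimide of 16 comes from an ammonia-induced lactone-to-imide switch of the trans γ-lactone ester 14 (last ring formed).
2. The C12–C13 bond is made by adding the β-carbon of ethyl 4-oxobutenoate 12, turned nucleophilic as an NHC homoenolate, to the aldehyde carbon of 11; the γ-lactone closes in the same step.
3. The 6β-OH and 8(17)-alkene of 11 come from the 7-en-6-one 6 by boryl conjugate addition, ketone reduction, C–B oxidation and exo-selective dehydration.
4. Enone 6 comes from 2α-chlorosclareolide 2 by lactone opening, dehydration, alkene isomerisation and allylic oxidation.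
5. Rings A and B (C-5, C-9, C-10) are taken intact from (+)-sclareolide 1 and C-2 is chlorinated by C–H functionalisation; no carbocycle is built.

Assumption: labdane numbering is used (Cl at C-2, ring OH at C-6, exocyclic alkene C-8(17), carbinol C-12, imide methine C-13), and the N-chloroamide of step 1 and the chiral triazolium salt of step 9 are bought.

**Route**

Step 1
Reactants: 1 (+)-sclareolide
Product: 2 2α-chlorosclareolide
Conditions: ArC(O)N(Cl)t-Bu (Ar = 3,5-(CF3)2C6H3, 1.2 equiv), Cs2CO3, PhH, blue LEDs, 55 °C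
Reagents that add atoms: N-tert-butyl-N-chloro-3,5-bis(trifluoromethyl)benzamide, CC(C)(C)N(Cl)C(=O)c1cc(cc(c1)C(F)(F)F)C(F)(F)F
Why: Alexanian-type amidyl-radical C–H chlorination; the lactone deactivates ring B and the quaternary C-4 and C-10 shield C-1 and C-3, so the C-2 methylene reacts, and chlorine is delivered to the C-2 radical from the open equatorial α-face (β-face blocked by the two axial methyls).

Step 2
Reactants: 2 2α-chlorosclareolide
Product: 3 hydroxy Weinreb amide
Conditions: MeNH(OMe)·HCl, AlMe3, CH2Cl2, 0 °C to rt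
Reagents that add atoms: N,O-dimethylhydroxylamine hydrochloride, CNOC.Cl
Why: Weinreb aminolysis of the lactone by the aluminium amide made in the flask frees the 8α-tertiary alcohol without touching any stereocentre.

Step 3
Reactants: 3 hydroxy Weinreb amide
Product: 4 exocyclic alkene Weinreb amide
Conditions: SOCl2, pyridine, CH2Cl2, −78 °C
Reagents that add atoms: none
Why: E2 dehydration of the tertiary chlorosulfite; the equatorial 8α leaving group has an anti-periplanar hydrogen only on the C-17 methyl, so the 8(17)-alkene forms.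

Step 4
Reactants: 4 exocyclic alkene Weinreb amide
Product: 5 7-ene Weinreb amide
Conditions: chloro[N,N′-bis(3,5-di-tert-butylsalicylidene)-2,3-dimethylbutane-2,3-diaminato]cobalt (3 mol %), PhSiH3 (6 mol %), PhH, rt
Reagents that add atoms: none
Why: Shenvi-type cobalt-hydride HAT isomerisation; H-atom transfer to C-17 gives the tertiary C-8 radical, and hydrogen is taken back from the open C-7 methylene rather than the shielded C-9 methine, giving the trisubstituted 7-ene.

Step 5
Reactants: 5 7-ene Weinreb amide
Product: 6 7-en-6-one Weinreb amide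
Conditions: Rh2(cap)4 (dirhodium tetracaprolactamate, 1 mol %), t-BuOOH (5 equiv), K2CO3, CH2Cl2, rt
Reagents that add atoms: tert-butyl hydroperoxide, CC(C)(C)OO
Why: Allylic C–H oxidation (tert-butylperoxyl H-abstraction, mixed peroxide, Kornblum–DeLaMare collapse); C-6 is the only allylic methylene, and the trans ring fusion at C-5 is the stable one.

Step 6
Reactants: 6 7-en-6-one Weinreb amide
Product: 9 6β,8α-diol Weinreb amide, via tertiary boronate 7 (not isolated), via boryl alcohol 8 (not isolated)
Conditions: CuCl (10 mol %), IMes·HCl (10 mol %), NaOt-Bu (30 mol %), B2pin2, MeOH, THF, rt; then NaBH4, 0 °C; then NaOH, H2O2, H2O, 0 °C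
Reagents that add atoms: hydrogen peroxide, OO
Why: Copper-boryl conjugate addition places boron on C-8 from the α-face (anti to the axial C-10 methyl); NaBH4 attacks the C-6 ketone from the α-face (β-face blocked by the syn-axial C-4 and C-10 methyls) to give the axial 6β-alcohol; stereoretentive C–B oxidation gives the 8α-alcohol.

Step 7
Reactants: 9 6β,8α-diol Weinreb amide
Product: 10 6β-hydroxy exocyclic alkene Weinreb amide
Conditions: SOCl2 (2.5 equiv), pyridine, CH2Cl2, −78 °C; cold aq. NaHCO3
Reagents that add atoms: none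
Why: Same chlorosulfite E2 dehydration as step 3 (equatorial 8α leaving group, so exocyclic alkene); the axial 6β-hydroxyl, flanked by two syn-axial methyls, is at most sulfinylated and comes back on cold hydrolysis.

Step 8
Reactants: 10 6β-hydroxy exocyclic alkene Weinreb amide
Product: 11 hydroxy aldehyde
Conditions: i-Bu2AlH (3 equiv), THF, −78 °C; aq. potassium sodium tartrate
Reagents that add atoms: none
Why: Weinreb amide reduction; the chelated tetrahedral aluminate releases the aldehyde only on work-up, and the first equivalent of hydride merely deprotonates the 6-OH.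

Step 9
Reactants: 11 hydroxy aldehyde; 12 ethyl (E)-4-oxobut-2-enoate
Product: 14 trans-lactone ester, via cis-lactone ester 13 (not isolated)
Conditions: (5aR,10bS)-2-mesityl-5a,10b-dihydro-4H,6H-indeno[2,1-b][1,2,4]triazolo[4,3-d][1,4]oxazin-2-ium chloride (15 mol %), DBU (15 mol %), Ti(Oi-Pr)4 (20 mol %), 4 Å MS, THF, rt, 12 (3 equiv) added over 10 h; then DBU (0.5 equiv), rt
Reagents that add atoms: none
Why: Proposed new method: the N-mesityl triazolylidene adds to the enal carbonyl of 12 to give the extended Breslow (homoenolate) species, whose β-carbon (C-13, normally a Michael-acceptor carbon) attacks the aldehyde carbon C-12 of 11 inside the chiral pocket through the usual cis-selective arrangement (setting C-12 as S), the alkoxide then acylates the acyl azolium at C-15 to close the γ-lactone and free the carbene, and DBU epimerises the ester-bearing C-13 of cis-lactone 13 to the more stable trans-lactone 14 (12S,13R); the closest known reactions are the NHC homoenolate annulation of enals with aldehydes (Bode–Glorius γ-butyrolactone synthesis) and homoenolate additions of this same 4-oxoenoate to imines, the new element being an enolisable aliphatic aldehyde as acceptor, which is why 12 is added slowly (against its self-annulation) and Ti(Oi-Pr)4 activates 11.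

Step 10
Reactants: 14 trans-lactone ester
Product: 16 haterumaimide F, via hydroxy amide ester 15 (not isolated)
Conditions: NH3 (2 M in MeOH, 5 equiv), 0 °C to rt; then K2CO3 (0.2 equiv), MeOH, rt; aq. NH4Cl
Reagents that add atoms: ammonia, N
Why: Ammonolysis of the γ-lactone gives the γ-hydroxy primary amide, whose nitrogen closes onto the neighbouring ethyl ester (intramolecular acyl substitution, succinimide formation) with loss of ethanol; C-12 and C-13 are not touched and the imide anion is the resting state under base.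

**Compound list**
1 | (+)-sclareolide | C[C@@]12CC[C@H]3C(C)(C)CCC[C@]3(C)[C@H]1CC(=O)O2 | starting material
2 | 2α-chlorosclareolide | C[C@@]12CC[C@H]3C(C)(C)C[C@H](Cl)C[C@]3(C)[C@H]1CC(=O)O2 | intermediate
3 | hydroxy Weinreb amide: 2α-chloro-8α-hydroxy-13,14,15,16-tetranorlabdan-12-oic acid N-methoxy-N-methylamide | C[C@@]1(O)CC[C@H]2C(C)(C)C[C@H](Cl)C[C@]2(C)[C@H]1CC(=O)N(C)OC | intermediate
4 | exocyclic alkene Weinreb amide: 2α-chloro-13,14,15,16-tetranorlabd-8(17)-en-12-oic acid N-methoxy-N-methylamide | C=C1CC[C@H]2C(C)(C)C[C@H](Cl)C[C@]2(C)[C@H]1CC(=O)N(C)OC | intermediate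
5 | 7-ene Weinreb amide: 2α-chloro-13,14,15,16-tetranorlabd-7-en-12-oic acid N-methoxy-N-methylamide | CC1=CC[C@H]2C(C)(C)C[C@H](Cl)C[C@]2(C)[C@H]1CC(=O)N(C)OC | intermediate
6 | 7-en-6-one Weinreb amide: 2α-chloro-6-oxo-13,14,15,16-tetranorlabd-7-en-12-oic acid N-methoxy-N-methylamide | CC1=CC(=O)[C@H]2C(C)(C)C[C@H](Cl)C[C@]2(C)[C@H]1CC(=O)N(C)OC | intermediate
7 | tertiary boronate: 8α-(pinacolboryl)-2α-chloro-6-oxo-13,14,15,16-tetranorlabdan-12-oic acid N-methoxy-N-methylamide | C[C@@]1(B3OC(C)(C)C(C)(C)O3)CC(=O)[C@H]2C(C)(C)C[C@H](Cl)C[C@]2(C)[C@H]1CC(=O)N(C)OC | intermediate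
8 | boryl alcohol: 8α-(pinacolboryl)-2α-chloro-6β-hydroxy-13,14,15,16-tetranorlabdan-12-oic acid N-methoxy-N-methylamide | C[C@@]1(B3OC(C)(C)C(C)(C)O3)C[C@@H](O)[C@H]2C(C)(C)C[C@H](Cl)C[C@]2(C)[C@H]1CC(=O)N(C)OC | intermediate
9 | 6β,8α-diol Weinreb amide: 2α-chloro-6β,8α-dihydroxy-13,14,15,16-tetranorlabdan-12-oic acid N-methoxy-N-methylamide | C[C@@]1(O)C[C@@H](O)[C@H]2C(C)(C)C[C@H](Cl)C[C@]2(C)[C@H]1CC(=O)N(C)OC | intermediate
10 | 6β-hydroxy exocyclic alkene Weinreb amide: 2α-chloro-6β-hydroxy-13,14,15,16-tetranorlabd-8(17)-en-12-oic acid N-methoxy-N-methylamide | C=C1C[C@@H](O)[C@H]2C(C)(C)C[C@H](Cl)C[C@]2(C)[C@H]1CC(=O)N(C)OC | intermediate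
11 | hydroxy aldehyde: 2α-chloro-6β-hydroxy-13,14,15,16-tetranorlabd-8(17)-en-12-al | C=C1C[C@@H](O)[C@H]2C(C)(C)C[C@H](Cl)C[C@]2(C)[C@H]1CC=O | intermediate
12 | ethyl (E)-4-oxobut-2-enoate | CCOC(=O)/C=C/C=O | starting material
13 | cis-lactone ester: ethyl (12S,13S)-2α-chloro-6β-hydroxylabd-8(17)-en-15,12-olid-16-oate | C=C1C[C@@H](O)[C@H]2C(C)(C)C[C@H](Cl)C[C@]2(C)[C@H]1C[C@@H]1OC(=O)C[C@@H]1C(=O)OCC | intermediate
14 | trans-lactone ester: ethyl (12S,13R)-2α-chloro-6β-hydroxylabd-8(17)-en-15,12-olid-16-oate | C=C1C[C@@H](O)[C@H]2C(C)(C)C[C@H](Cl)C[C@]2(C)[C@H]1C[C@@H]1OC(=O)C[C@H]1C(=O)OCC | intermediate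
15 | hydroxy amide ester: ethyl (12S,13R)-15-amino-2α-chloro-6β,12-dihydroxy-15-oxolabd-8(17)-en-16-oate | C=C1C[C@@H](O)[C@H]2C(C)(C)C[C@H](Cl)C[C@]2(C)[C@H]1C[C@H](O)[C@@H](CC(N)=O)C(=O)OCC | intermediate
16 | haterumaimide F | C=C1C[C@@H](O)[C@H]2C(C)(C)C[C@H](Cl)C[C@]2(C)[C@H]1C[C@H](O)[C@H]1CC(=O)NC1=O | target

**Totals**
Total step count: 10. Longest linear sequence: 10 steps (from 1; 12 is bought).

**Three steps most likely to fail, each with one fallback**

Step 9 (homoenolate annulation). The aliphatic, β-branched aldehyde 11 is a weaker acceptor than 12 itself, so self-annulation of 12, β-protonation of the homoenolate and acyl-anion chemistry of 11 all compete. The facial sense at C-12 is assigned by analogy, not by precedent on this substrate. The fallback changes the polarity pattern to an acyl-anion addition. It sets out from 11 and comes back at 16. A thiazolium-catalysed Stetter addition of 11 to maleimide (3-benzyl-5-(2-hydroxyethyl)-4-methylthiazolium chloride, Et3N, EtOH, 70 °C) gives the β-keto imide F1, whose C-13 centre epimerises freely. A dynamic kinetic asymmetric transfer hydrogenation (RuCl(p-cymene)[(S,S)-TsDPEN], HCO2H/Et3N 5:2, CH2Cl2, rt) then sets C-12 and C-13 together and gives 16 directly.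

Step 6 (boryl conjugate addition to the hindered β,β-disubstituted enone, telescoped with reduction and oxidation). The C-8 terminus is flanked by the C-9 methine and the C-10 quaternary centre, so the copper-boryl addition may stall. The fallback replaces boron by an epoxide. It sets out from 6 and comes back at 9. Nucleophilic epoxidation (H2O2, NaOH, MeOH, 0 °C; α-face attack) gives the 7α,8α-epoxy ketone F2. SmI2 (THF/MeOH, −90 °C) cleaves the C-7–O bond to give the 8α-hydroxy ketone F3. NaBH4 (MeOH, 0 °C) then gives 9.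

Step 7 (dehydration of the tertiary alcohol next to a free secondary alcohol). If the 6β-hydroxyl is sulfinylated and eliminated, or ring alkenes form, the step fails. The fallback masks the 6β-oxygen before the tertiary alcohol exists. It sets out from 8 (isolated by working up step 6 before the peroxide is added) and comes back at 10. Et3SiOTf/2,6-lutidine gives the silyl ether boronate F4. NaBO3·4H2O (THF/H2O) oxidises the C–B bond to give the silyl ether tertiary alcohol F5. SOCl2/pyridine (−78 °C) gives the silyl ether alkene F6. Bu4NF (THF) then returns 10.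

**Further compounds**
F1 | step 9 | β-keto imide: 3-acylsuccinimide from 11 and maleimide (C-13 labile) | C=C1C[C@@H](O)[C@H]2C(C)(C)C[C@H](Cl)C[C@]2(C)[C@H]1CC(=O)C1CC(=O)NC1=O
F2 | step 6 | 7α,8α-epoxy ketone Weinreb amide | C[C@@]12O[C@@H]1C(=O)[C@H]3C(C)(C)C[C@H](Cl)C[C@]3(C)[C@H]2CC(=O)N(C)OC
F3 | step 6 | 8α-hydroxy ketone Weinreb amide | C[C@@]1(O)CC(=O)[C@H]2C(C)(C)C[C@H](Cl)C[C@]2(C)[C@H]1CC(=O)N(C)OC
F4 | step 7 | silyl ether boronate: 6β-triethylsilyloxy 8α-pinacolboryl Weinreb amide | C[C@@]1(B3OC(C)(C)C(C)(C)O3)C[C@@H](O[Si](CC)(CC)CC)[C@H]2C(C)(C)C[C@H](Cl)C[C@]2(C)[C@H]1CC(=O)N(C)OC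
F5 | step 7 | silyl ether tertiary alcohol: 6β-triethylsilyloxy 8α-hydroxy Weinreb amide | C[C@@]1(O)C[C@@H](O[Si](CC)(CC)CC)[C@H]2C(C)(C)C[C@H](Cl)C[C@]2(C)[C@H]1CC(=O)N(C)OC
F6 | step 7 | silyl ether alkene: 6β-triethylsilyloxy 8(17)-ene Weinreb amide | C=C1C[C@@H](O[Si](CC)(CC)CC)[C@H]2C(C)(C)C[C@H](Cl)C[C@]2(C)[C@H]1CC(=O)N(C)OC
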